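**Retrosynthetic overview**
- The target (micareic acid) is reached by hydrogenolysis of its ring-A benzyl ester; benzyl is used because a 2,6-disubstituted benzoate ester cannot be saponified cleanly.
- The diaryl ether C–O bond is the key disconnection: a proposed carboxylate-directed ortho-C–H aryloxylation of 2-heptyl-4-methoxybenzoic acid (ring B) with the 4-OH of benzyl 2-heptyl-4,6-dihydroxybenzoate (ring A).
- Ring A piece: 5-heptylresorcinol, ortho-carboxylation, then benzyl ester formation.
- Ring B piece: methyl 2-bromo-4-methoxybenzoate, Negishi heptylation, then saponification.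
- No ring is formed; both benzene rings are bought. Order: ring A functionalised (steps 1–2), ring B functionalised (steps 3–4), rings joined (step 5), deprotection (step 6).

Assumption: the target has no stereocentre and no hindered axis, so the "single enantiomer" is the one achiral compound; 5-heptylresorcinol is taken as a catalogue chemical.

**Step 1**
Reactants: 1 5-heptylresorcinol (5-heptylbenzene-1,3-diol)
Product: 2 2-heptyl-4,6-dihydroxybenzoic acid
Conditions: MMC (2 M in DMF, 6 equiv), 120 °C, N2 sweep, 2 h; then cold 2 M HCl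
Reagents that add atoms: methyl magnesium carbonate (methoxymagnesium methyl carbonate, Stiles reagent), CO[Mg]OC(=O)OC
Why: Chelation-controlled ortho-carboxylation of a phenol (Kolbe–Schmitt type with the Stiles reagent); the magnesium phenoxide delivers CO2 to the carbon ortho to one OH and para to the other, the usual outcome for 5-alkylresorcinols; no stereocentre is formed.

**Step 2**
Reactants: 2 2-heptyl-4,6-dihydroxybenzoic acid
Product: 3 benzyl 2-heptyl-4,6-dihydroxybenzoate
Conditions: BnBr (1.05 equiv), KHCO3 (1.1 equiv), DMF, rt, 16 h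
Reagents that add atoms: benzyl bromide, BrCc1ccccc1
Why: Carboxylate O-alkylation (SN2); bicarbonate deprotonates only the carboxylic acid, so both phenols stay free.

**Step 3**
Reactants: 4 methyl 2-bromo-4-methoxybenzoate; 5 n-heptylzinc bromide (0.5 M in THF)
Product: 6 methyl 2-heptyl-4-methoxybenzoate
Conditions: Pd(dppf)Cl2 (3 mol%), THF, 60 °C
Reagents that add atoms: none
Why: Negishi sp2–sp3 cross-coupling; the wide-bite-angle dppf ligand lets reductive elimination outrun β-hydride elimination, and the ester tolerates the organozinc.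

**Step 4**
Reactants: 6 methyl 2-heptyl-4-methoxybenzoate
Product: 7 2-heptyl-4-methoxybenzoic acid
Conditions: LiOH·H2O (3 equiv), THF/MeOH/H2O, 60 °C; then 1 M HCl
Reagents that add atoms: lithium hydroxide, [Li+].[OH-]
Why: Saponification (BAc2) of a mono-ortho-substituted methyl benzoate; the aryl methyl ether and the alkyl chain are inert.

**Step 5**
Reactants: 7 2-heptyl-4-methoxybenzoic acid (1.5 equiv); 3 benzyl 2-heptyl-4,6-dihydroxybenzoate (1.0 equiv)
Product: 9 2-{4-[(benzyloxy)carbonyl]-3-heptyl-5-hydroxyphenoxy}-6-heptyl-4-methoxybenzoic acid, via copper(II) acetate 2-heptyl-4-methoxybenzoate 8 (not isolated)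
Conditions: Cu(OAc)2 (3 equiv), 4 Å MS, DMSO, N2, 100 °C, 12 h; then 1 M HCl
Reagents that add atoms: none
Why: Proposed new method: a native-carboxylate-directed, copper(II)-mediated ortho-C–H aryloxylation that keeps the CO2H. Acid 7 exchanges onto Cu(OAc)2 to give 8, and acetate-assisted concerted metalation–deprotonation cuprates the only free ortho C–H (C6; C2 carries the heptyl group). A second Cu(II) oxidises the aryl–copper species to Cu(III), the more acidic, non-hydrogen-bonded 4-OH of 3 binds as phenoxide, and C–O reductive elimination closes the diaryl ether. The ester-deactivated phenol and the N2 atmosphere limit phenol oxidation, and the absence of silver and phenanthroline ligands at ≤100 °C limits protodecarboxylation. The closest known reaction types are the copper-mediated ortho-C–H aryloxylation of benzamides carrying a bidentate 8-aminoquinoline auxiliary, the ortho-acyloxylation of cupric benzoates, and the carboxylate-directed Cu/Ag alkoxylation that ends with loss of CO2.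

**Step 6**
Reactants: 9 2-{4-[(benzyloxy)carbonyl]-3-heptyl-5-hydroxyphenoxy}-6-heptyl-4-methoxybenzoic acid
Product: 10 2-(4-carboxy-3-heptyl-5-hydroxyphenoxy)-6-heptyl-4-methoxybenzoic acid (micareic acid, the target)
Conditions: H2 (1 atm), 10% Pd/C, EtOAc, rt
Reagents that add atoms: none
Why: Catalytic hydrogenolysis of the benzyl ester; the diaryl ether, aryl methyl ether and free acids are untouched, and the neutral room-temperature conditions avoid decarboxylation of the salicylic-type acid.

**Compound list**
1 | 5-heptylresorcinol (5-heptylbenzene-1,3-diol) | CCCCCCCc1cc(O)cc(O)c1 | starting material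
2 | 2-heptyl-4,6-dihydroxybenzoic acid | CCCCCCCc1cc(O)cc(O)c1C(=O)O | intermediate
3 | benzyl 2-heptyl-4,6-dihydroxybenzoate | CCCCCCCc1cc(O)cc(O)c1C(=O)OCc1ccccc1 | intermediate
4 | methyl 2-bromo-4-methoxybenzoate | COC(=O)c1ccc(OC)cc1Br | starting material
5 | n-heptylzinc bromide | CCCCCCC[Zn]Br | starting material
6 | methyl 2-heptyl-4-methoxybenzoate | CCCCCCCc1cc(OC)ccc1C(=O)OC | intermediate
7 | 2-heptyl-4-methoxybenzoic acid | CCCCCCCc1cc(OC)ccc1C(=O)O | intermediate
8 | copper(II) acetate 2-heptyl-4-methoxybenzoate (mixed carboxylate, formed in the flask) | CCCCCCCc1cc(OC)ccc1C(=O)O[Cu]OC(C)=O | intermediate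
9 | 2-{4-[(benzyloxy)carbonyl]-3-heptyl-5-hydroxyphenoxy}-6-heptyl-4-methoxybenzoic acid | CCCCCCCc1cc(Oc2cc(OC)cc(CCCCCCC)c2C(=O)O)cc(O)c1C(=O)OCc1ccccc1 | intermediate
10 | 2-(4-carboxy-3-heptyl-5-hydroxyphenoxy)-6-heptyl-4-methoxybenzoic acid (micareic acid) | CCCCCCCc1cc(Oc2cc(OC)cc(CCCCCCC)c2C(=O)O)cc(O)c1C(=O)O | target

**Step count**
Total steps: 6. Longest linear sequence: 4 (steps 1, 2, 5, 6 or steps 3, 4, 5, 6).

**Steps most likely to fail, with fallbacks**

Step 5 (the proposed new C–H aryloxylation). A single carboxylate may not hold copper well enough for C–H cupration, and protodecarboxylation or oxidative phenol coupling may compete. The fallback uses known chemistry, sets out from 3 and comes back at 9. One portion of 3 is methylated at the free 4-OH (MeI, K2CO3, acetone, reflux; the 2-OH is hydrogen-bonded to the ester and stays) to give benzyl 2-heptyl-6-hydroxy-4-methoxybenzoate F1. Hydrogenolysis (H2, Pd/C, EtOAc) gives 2-heptyl-6-hydroxy-4-methoxybenzoic acid F2. F2 is condensed with a second portion of 3 at its 4-OH (TFAA, toluene, rt) to give the depside benzyl 2-heptyl-4-[(2-heptyl-6-hydroxy-4-methoxybenzoyl)oxy]-6-hydroxybenzoate F3. K2CO3 in DMSO then triggers a Smiles rearrangement: the ring-B phenoxide attacks the ester-bearing carbon of ring A, which is para to CO2Bn, and the carboxylate leaves. Acidification gives 9.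

Step 1 (MMC carboxylation). Yields are moderate and the product acid decarboxylates easily. The fallback sets out from 1 and comes back at 2, replacing direct carboxylation by formylation and oxidation. Vilsmeier–Haack reaction (POCl3, DMF, 0 °C to rt) gives [(2-heptyl-4,6-dihydroxyphenyl)methylidene]dimethylammonium chloride F4. Aqueous hydrolysis of F4 gives 2-heptyl-4,6-dihydroxybenzaldehyde F5. Pinnick oxidation (NaClO2, NaH2PO4, 2-methyl-2-butene, t-BuOH/H2O) then gives 2.

Step 3 (alkyl Negishi coupling next to an ortho ester). β-Hydride elimination, chain isomerisation or reduction of the bromide may compete. The fallback sets out from 4 and comes back at 6. Sonogashira coupling with 1-heptyne (Pd(PPh3)2Cl2, CuI, Et3N, 60 °C) gives methyl 2-(hept-1-yn-1-yl)-4-methoxybenzoate F6. Hydrogenation of F6 (H2, Pd/C, EtOAc) gives 6.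

**Further compounds**
F1 | step 5 | benzyl 2-heptyl-6-hydroxy-4-methoxybenzoate | CCCCCCCc1cc(OC)cc(O)c1C(=O)OCc1ccccc1
F2 | step 5 | 2-heptyl-6-hydroxy-4-methoxybenzoic acid | CCCCCCCc1cc(OC)cc(O)c1C(=O)O
F3 | step 5 | benzyl 2-heptyl-4-[(2-heptyl-6-hydroxy-4-methoxybenzoyl)oxy]-6-hydroxybenzoate | CCCCCCCc1cc(OC)cc(O)c1C(=O)Oc1cc(O)c(C(=O)OCc2ccccc2)c(CCCCCCC)c1
F4 | step 1 | [(2-heptyl-4,6-dihydroxyphenyl)methylidene]dimethylammonium chloride | CCCCCCCc1cc(O)cc(O)c1C=[N+](C)C.[Cl-]
F5 | step 1 | 2-heptyl-4,6-dihydroxybenzaldehyde | CCCCCCCc1cc(O)cc(O)c1C=O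
F6 | step 3 | methyl 2-(hept-1-yn-1-yl)-4-methoxybenzoate | CCCCCC#Cc1cc(OC)ccc1C(=O)OC
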